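**Retrosynthetic overview**
- Target ⇐ desilylated acetate: Dess–Martin oxidation of the C12′ carbinol to the ketone; the hydroquinone goes to the quinone in the same pot and is returned by dithionite.
- C1′–C2′ bond, C3′ methyl and the 2′E alkene ⇐ Zr-catalysed methylalumination of a homopropargylic alcohol, then Pd-catalysed coupling with a benzylic bromide made from 2,6-dimethylhydroquinone.
- C4′–C5′ bond and C5′ (S) ⇐ chiral phosphoric acid-catalysed propargylboration of a farnesal-type enal.
- C12′–C13′ ⇐ α-selective prenylbarium addition to an α-methyl aldehyde; C11′ (S) ⇐ a new carbene-catalysed redox esterification of an α-methyl enal with enantioselective protonation (first stereocentre).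
- C5′–C12′ backbone ⇐ geraniol by terminal SeO2 oxidation. No ring is formed; the arene is carried intact.

Assumption: side-chain carbons are numbered C1′ (benzylic) to C16′, and the SMILES is read as 2′E,6′E,5′S,11′S. The C12′ carbinol is carried as an epimer mixture (RS) because it ends as the ketone.

**Route**

Step 1
Reactants: 1 geraniol
Product: 2 tert-butyl{[(2E)-3,7-dimethylocta-2,6-dien-1-yl]oxy}dimethylsilane
Conditions: TBSCl, imidazole, CH2Cl2, 0 °C to rt
Reagents that add atoms: tert-butyldimethylsilyl chloride, CC(C)(C)[Si](C)(C)Cl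
Why: Imidazole-mediated silylation masks the primary allylic alcohol (future C5′) so that the allylic oxidation, the carbene step and the hydride reduction leave it alone.

Step 2
Reactants: 2 tert-butyl{[(2E)-3,7-dimethylocta-2,6-dien-1-yl]oxy}dimethylsilane
Product: 4 (2E,6E)-8-[(tert-butyldimethylsilyl)oxy]-2,6-dimethylocta-2,6-dienal, via allylic alcohol 3 (not isolated)
Conditions: SeO2 (0.3 equiv), t-BuOOH, salicylic acid (cat.), CH2Cl2, rt; filter; then MnO2, CH2Cl2, rt
Reagents that add atoms: tert-butyl hydroperoxide, CC(C)(C)OO (its oxygen is relayed by selenium dioxide, O=[Se]=O)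
Why: SeO2/t-BuOOH allylic oxidation goes to the (E)-methyl of the terminal trisubstituted alkene (the other alkene is deactivated by the allylic silyloxy group), and MnO2 takes the allylic alcohol to the enal.

Step 3
Reactants: 4 (2E,6E)-8-[(tert-butyldimethylsilyl)oxy]-2,6-dimethylocta-2,6-dienal
Product: 5 methyl (2S,6E)-8-[(tert-butyldimethylsilyl)oxy]-2,6-dimethyloct-6-enoate
Conditions: aminoindanol-derived N-C6F5 triazolium tetrafluoroborate (10 mol%, antipode chosen to give 2S), i-Pr2NEt (20 mol%), MeOH (5 equiv), 2,6-dibromo-4-methylphenol (1 equiv), toluene, 0 °C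
Reagents that add atoms: methanol, CO
Why: Proposed new method: the carbene adds to the enal to give a Breslow intermediate, β-protonation at C10′ gives an azolium enol of fixed geometry, and phenol-relayed C-protonation on the face left open by the aminoindane wall sets C11′ (S) before methanol releases the ester from the acyl azolium; the closest known reactions are carbene-catalysed redox esterification of enals (racemic) and enantioselective protonation of azolium enolates from α-chloro aldehydes and α-fluoro enals, which have not been extended to an α-alkyl β-alkyl enal.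

Step 4
Reactants: 5 methyl (2S,6E)-8-[(tert-butyldimethylsilyl)oxy]-2,6-dimethyloct-6-enoate
Product: 6 (2S,6E)-8-[(tert-butyldimethylsilyl)oxy]-2,6-dimethyloct-6-enal
Conditions: i-Bu2AlH (1.1 equiv), CH2Cl2, −78 °C; MeOH, aq. potassium sodium tartrate
Reagents that add atoms: none
Why: Ester half-reduction stops at the aluminium hemiacetal at −78 °C and gives the α-methyl aldehyde on work-up without touching C11′; the aldehyde is used crude.

Step 5
Reactants: 6 (2S,6E)-8-[(tert-butyldimethylsilyl)oxy]-2,6-dimethyloct-6-enal; 7 prenyl chloride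
Product: 10 (2E,7S,8RS)-1,8-bis[(tert-butyldimethylsilyl)oxy]-3,7,11-trimethyldodeca-2,10-diene, via prenylbarium chloride 8 (not isolated), via barium alkoxide 9 (not isolated)
Conditions: 7, Ba (from BaI2, lithium biphenylide), THF, −78 °C; then 6; then TBSOTf, 2,6-lutidine, −78 to 0 °C
Reagents that add atoms: tert-butyldimethylsilyl trifluoromethanesulfonate, CC(C)(C)[Si](C)(C)OS(=O)(=O)C(F)(F)F
Why: Allylic barium reagents add to aldehydes through the less substituted α-carbon (Yamamoto allylbarium addition), giving the linear prenyl carbinol, which is silylated in the same flask; the new carbinol centre is left as a mixture.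

Step 6
Reactants: 10 (2E,7S,8RS)-1,8-bis[(tert-butyldimethylsilyl)oxy]-3,7,11-trimethyldodeca-2,10-diene
Product: 11 (2E,7S,8RS)-8-[(tert-butyldimethylsilyl)oxy]-3,7,11-trimethyldodeca-2,10-dienal
Conditions: DDQ (1.5 equiv), CH2Cl2/pH 7 buffer, rt
Reagents that add atoms: none
Why: DDQ abstracts hydride only from the allylic C–H next to the primary silyloxy group, and the oxocarbenium ion collapses to the (E)-enal (oxidative desilylation of an allylic silyl ether); the non-allylic secondary silyl ether stays.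

Step 7
Reactants: 11 (2E,7S,8RS)-8-[(tert-butyldimethylsilyl)oxy]-3,7,11-trimethyldodeca-2,10-dienal; 12 allenylboronic acid pinacol ester
Product: 13 (4S,5E,10S,11RS)-11-[(tert-butyldimethylsilyl)oxy]-6,10,14-trimethylpentadeca-5,13-dien-1-yn-4-ol
Conditions: (S)-TRIP phosphoric acid (10 mol%), toluene, −20 °C
Reagents that add atoms: none
Why: Chiral phosphoric acid-catalysed propargylboration runs through a six-membered SE2′ transition state in which the acid binds the boronate oxygen and the formyl hydrogen, so C5′ is set as S under catalyst control (the (R)-acid gives R carbinols with aryl and alkenyl aldehydes).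

Step 8
Reactants: 14 2,6-dimethylhydroquinone
Product: 15 1,4-bis[(tert-butyldimethylsilyl)oxy]-2,6-dimethylbenzene
Conditions: TBSCl (2.5 equiv), imidazole, DMF, 50 °C
Reagents that add atoms: tert-butyldimethylsilyl chloride, CC(C)(C)[Si](C)(C)Cl
Why: Silylation of both phenols, the hindered one included at 50 °C, protects the hydroquinone against oxidation and against the aluminium reagents of step 10.

Step 9
Reactants: 15 1,4-bis[(tert-butyldimethylsilyl)oxy]-2,6-dimethylbenzene
Product: 16 2,5-bis[(tert-butyldimethylsilyl)oxy]-3-methylbenzyl bromide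
Conditions: N-bromosuccinimide (0.95 equiv), AIBN (cat.), PhCF3, 80 °C
Reagents that add atoms: N-bromosuccinimide, BrN1C(=O)CCC1=O
Why: Wohl–Ziegler benzylic bromination; the two methyl groups are equivalent, so only one monobromide can form, and the bulky silyl ethers hold back ring bromination.

Step 10
Reactants: 13 (4S,5E,10S,11RS)-11-[(tert-butyldimethylsilyl)oxy]-6,10,14-trimethylpentadeca-5,13-dien-1-yn-4-ol; 16 2,5-bis[(tert-butyldimethylsilyl)oxy]-3-methylbenzyl bromide
Product: 18 (2E,5S,6E,11S,12RS)-1-{2,5-bis[(tert-butyldimethylsilyl)oxy]-3-methylphenyl}-12-[(tert-butyldimethylsilyl)oxy]-3,7,11,15-tetramethylhexadeca-2,6,14-trien-5-ol, via alkenylalane 17 (not isolated)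
Conditions: Me3Al (3 equiv), Cp2ZrCl2 (0.25 equiv), ClCH2CH2Cl, 0 °C to rt; volatiles removed; then 16, Pd(PPh3)4 (5 mol%), THF, rt
Reagents that add atoms: trimethylaluminium, C[Al](C)C
Why: Negishi zirconium-catalysed syn-methylalumination puts methyl on the internal and aluminium on the terminal alkyne carbon (the hydroxyl rides as its aluminium alkoxide), and the Pd-catalysed alkenylalane–benzyl bromide coupling goes with retention, forming C1′–C2′ and fixing the 2′E alkene.

Step 11
Reactants: 18 (2E,5S,6E,11S,12RS)-1-{2,5-bis[(tert-butyldimethylsilyl)oxy]-3-methylphenyl}-12-[(tert-butyldimethylsilyl)oxy]-3,7,11,15-tetramethylhexadeca-2,6,14-trien-5-ol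
Product: 19 (2E,5S,6E,11S,12RS)-1-{2,5-bis[(tert-butyldimethylsilyl)oxy]-3-methylphenyl}-12-[(tert-butyldimethylsilyl)oxy]-3,7,11,15-tetramethylhexadeca-2,6,14-trien-5-yl acetate
Conditions: Ac2O, pyridine, DMAP (cat.), CH2Cl2, 0 °C to rt
Reagents that add atoms: acetic anhydride, CC(=O)OC(C)=O
Why: DMAP-catalysed acetylation of the only free hydroxyl, with retention at C5′.

Step 12
Reactants: 19 (2E,5S,6E,11S,12RS)-1-{2,5-bis[(tert-butyldimethylsilyl)oxy]-3-methylphenyl}-12-[(tert-butyldimethylsilyl)oxy]-3,7,11,15-tetramethylhexadeca-2,6,14-trien-5-yl acetate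
Product: 20 (2E,5S,6E,11S,12RS)-1-(2,5-dihydroxy-3-methylphenyl)-12-hydroxy-3,7,11,15-tetramethylhexadeca-2,6,14-trien-5-yl acetate
Conditions: Bu4NF/AcOH (1:1, 6 equiv), THF, rt to 40 °C, under argon
Reagents that add atoms: none
Why: Fluoride cleaves the two aryl silyl ethers and the secondary silyl ether, and the acetic acid buffer keeps the allylic acetate from hydrolysis.

Step 13
Reactants: 20 (2E,5S,6E,11S,12RS)-1-(2,5-dihydroxy-3-methylphenyl)-12-hydroxy-3,7,11,15-tetramethylhexadeca-2,6,14-trien-5-yl acetate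
Product: 22 (2E,5S,6E,11S)-1-(2,5-dihydroxy-3-methylphenyl)-3,7,11,15-tetramethyl-12-oxohexadeca-2,6,14-trien-5-yl acetate, via keto quinone 21 (not isolated)
Conditions: Dess–Martin periodinane (3 equiv), CH2Cl2, 0 °C to rt; then aq. Na2S2O4
Reagents that add atoms: none
Why: Dess–Martin oxidation makes the C12′ ketone under non-basic conditions that neither epimerise C11′ nor conjugate the β,γ-alkene; the hydroquinone is oxidised to the quinone alongside and is reduced back by dithionite in the work-up.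

**Compound list**
1 | geraniol | CC(C)=CCC/C(C)=C/CO | starting material
2 | tert-butyl{[(2E)-3,7-dimethylocta-2,6-dien-1-yl]oxy}dimethylsilane | CC(C)=CCC/C(C)=C/CO[Si](C)(C)C(C)(C)C | intermediate
3 | (2E,6E)-8-[(tert-butyldimethylsilyl)oxy]-2,6-dimethylocta-2,6-dien-1-ol | OC/C(C)=C/CC/C(C)=C/CO[Si](C)(C)C(C)(C)C | intermediate
4 | (2E,6E)-8-[(tert-butyldimethylsilyl)oxy]-2,6-dimethylocta-2,6-dienal | O=C/C(C)=C/CC/C(C)=C/CO[Si](C)(C)C(C)(C)C | intermediate
5 | methyl (2S,6E)-8-[(tert-butyldimethylsilyl)oxy]-2,6-dimethyloct-6-enoate | COC(=O)[C@@H](C)CCC/C(C)=C/CO[Si](C)(C)C(C)(C)C | intermediate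
6 | (2S,6E)-8-[(tert-butyldimethylsilyl)oxy]-2,6-dimethyloct-6-enal | O=C[C@@H](C)CCC/C(C)=C/CO[Si](C)(C)C(C)(C)C | intermediate
7 | prenyl chloride (1-chloro-3-methylbut-2-ene) | CC(C)=CCCl | starting material
8 | prenylbarium chloride | CC(C)=C[CH2-].[Ba+2].[Cl-] | intermediate
9 | barium chloride alkoxide of (2E,7S,8RS)-1-[(tert-butyldimethylsilyl)oxy]-3,7,11-trimethyldodeca-2,10-dien-8-ol | CC(C)=CCC([O-])[C@@H](C)CCC/C(C)=C/CO[Si](C)(C)C(C)(C)C.[Ba+2].[Cl-] | intermediate
10 | (2E,7S,8RS)-1,8-bis[(tert-butyldimethylsilyl)oxy]-3,7,11-trimethyldodeca-2,10-diene | CC(C)=CCC(O[Si](C)(C)C(C)(C)C)[C@@H](C)CCC/C(C)=C/CO[Si](C)(C)C(C)(C)C | intermediate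
11 | (2E,7S,8RS)-8-[(tert-butyldimethylsilyl)oxy]-3,7,11-trimethyldodeca-2,10-dienal | CC(C)=CCC(O[Si](C)(C)C(C)(C)C)[C@@H](C)CCC/C(C)=C/C=O | intermediate
12 | allenylboronic acid pinacol ester | C=C=CB1OC(C)(C)C(C)(C)O1 | starting material
13 | (4S,5E,10S,11RS)-11-[(tert-butyldimethylsilyl)oxy]-6,10,14-trimethylpentadeca-5,13-dien-1-yn-4-ol | O[C@H](/C=C(\C)CCC[C@H](C)C(O[Si](C)(C)C(C)(C)C)CC=C(C)C)CC#C | intermediate
14 | 2,6-dimethylhydroquinone | Cc1cc(O)cc(C)c1O | starting material
15 | 1,4-bis[(tert-butyldimethylsilyl)oxy]-2,6-dimethylbenzene | Cc1cc(O[Si](C)(C)C(C)(C)C)cc(C)c1O[Si](C)(C)C(C)(C)C | intermediate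
16 | 2,5-bis[(tert-butyldimethylsilyl)oxy]-3-methylbenzyl bromide | BrCc1cc(O[Si](C)(C)C(C)(C)C)cc(C)c1O[Si](C)(C)C(C)(C)C | intermediate
17 | (E)-alkenyl(dimethyl)alane of 13, hydroxyl as its dimethylaluminium alkoxide | C[Al](C)O[C@H](/C=C(\C)CCC[C@H](C)C(O[Si](C)(C)C(C)(C)C)CC=C(C)C)C/C(C)=C/[Al](C)C | intermediate
18 | (2E,5S,6E,11S,12RS)-1-{2,5-bis[(tert-butyldimethylsilyl)oxy]-3-methylphenyl}-12-[(tert-butyldimethylsilyl)oxy]-3,7,11,15-tetramethylhexadeca-2,6,14-trien-5-ol | O[C@H](/C=C(\C)CCC[C@H](C)C(O[Si](C)(C)C(C)(C)C)CC=C(C)C)C/C(C)=C/Cc1cc(O[Si](C)(C)C(C)(C)C)cc(C)c1O[Si](C)(C)C(C)(C)C | intermediate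
19 | (2E,5S,6E,11S,12RS)-1-{2,5-bis[(tert-butyldimethylsilyl)oxy]-3-methylphenyl}-12-[(tert-butyldimethylsilyl)oxy]-3,7,11,15-tetramethylhexadeca-2,6,14-trien-5-yl acetate | CC(=O)O[C@H](/C=C(\C)CCC[C@H](C)C(O[Si](C)(C)C(C)(C)C)CC=C(C)C)C/C(C)=C/Cc1cc(O[Si](C)(C)C(C)(C)C)cc(C)c1O[Si](C)(C)C(C)(C)C | intermediate
20 | (2E,5S,6E,11S,12RS)-1-(2,5-dihydroxy-3-methylphenyl)-12-hydroxy-3,7,11,15-tetramethylhexadeca-2,6,14-trien-5-yl acetate | CC(=O)O[C@H](/C=C(\C)CCC[C@H](C)C(O)CC=C(C)C)C/C(C)=C/Cc1cc(O)cc(C)c1O | intermediate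
21 | (2E,5S,6E,11S)-3,7,11,15-tetramethyl-1-(5-methyl-3,6-dioxocyclohexa-1,4-dien-1-yl)-12-oxohexadeca-2,6,14-trien-5-yl acetate | CC(=O)O[C@H](/C=C(\C)CCC[C@H](C)C(=O)CC=C(C)C)C/C(C)=C/CC1=CC(=O)C=C(C)C1=O | intermediate
22 | (2E,5S,6E,11S)-1-(2,5-dihydroxy-3-methylphenyl)-3,7,11,15-tetramethyl-12-oxohexadeca-2,6,14-trien-5-yl acetate (CNP0102989.1) | CC(=O)O[C@H](/C=C(\C)CCC[C@H](C)C(=O)CC=C(C)C)C/C(C)=C/Cc1cc(O)cc(C)c1O | target

**Step count and risks**
Total steps: 13. Longest linear sequence: 11 (steps 1–7 and 10–13, from geraniol); the arene branch is steps 8–9.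

The three steps most likely to fail:

1. Step 3 (the new carbene step: the α-methyl enal may turn over slowly or be protonated with low selectivity). The fallback sets out from compound 3, which is isolated after the SeO2 stage instead of being oxidised further. Hydroxyl-directed asymmetric hydrogenation with Ru(OAc)2[(S)-BINAP] and H2 (50 atm) in MeOH, the ligand antipode being fixed by a Mosher check on the first run, gives (2S,6E)-8-[(tert-butyldimethylsilyl)oxy]-2,6-dimethyloct-6-en-1-ol F1; the allylic silyl ether alkene has no free hydroxyl and is not reduced. Dess–Martin oxidation of F1 then gives the aldehyde, so the route is rejoined at compound 6.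

2. Step 7 (the β,β-disubstituted enal is a weaker electrophile than the aldehydes this catalysis has been shown on, so rate and selectivity may drop). The fallback sets out from compound 11 and replaces catalyst control by stoichiometric reagent control. Allenylboronic acid and diisopropyl tartrate give diisopropyl (4R,5R)-2-(propa-1,2-dien-1-yl)-1,3,2-dioxaborolane-4,5-dicarboxylate F2 (its mirror image is used if a test run shows the opposite sense), which propargylates 11 in toluene at −78 °C. The route is rejoined at compound 13.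

3. Step 10 (a one-pot sequence with a free hydroxyl, excess Me3Al and a hindered benzylic bromide). The fallback sets out from compound 13 and reverses the polarity of the coupling. The same methylalumination is quenched with I2 to give (1E,4S,5E,10S,11RS)-11-[(tert-butyldimethylsilyl)oxy]-1-iodo-2,6,10,14-tetramethylpentadeca-1,5,13-trien-4-ol F3. Separately, zinc insertion into 16 (Zn, LiCl, THF) gives {2,5-bis[(tert-butyldimethylsilyl)oxy]-3-methylbenzyl}zinc bromide F4. Negishi coupling of F3 with F4 (Pd(PPh3)4, THF) rejoins the route at compound 18.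

**Further compounds**
F1 | step 3 | (2S,6E)-8-[(tert-butyldimethylsilyl)oxy]-2,6-dimethyloct-6-en-1-ol | OC[C@@H](C)CCC/C(C)=C/CO[Si](C)(C)C(C)(C)C
F2 | step 7 | diisopropyl (4R,5R)-2-(propa-1,2-dien-1-yl)-1,3,2-dioxaborolane-4,5-dicarboxylate | C=C=CB1O[C@@H](C(=O)OC(C)C)[C@H](C(=O)OC(C)C)O1
F3 | step 10 | (1E,4S,5E,10S,11RS)-11-[(tert-butyldimethylsilyl)oxy]-1-iodo-2,6,10,14-tetramethylpentadeca-1,5,13-trien-4-ol | O[C@H](/C=C(\C)CCC[C@H](C)C(O[Si](C)(C)C(C)(C)C)CC=C(C)C)C/C(C)=C/I
F4 | step 10 | {2,5-bis[(tert-butyldimethylsilyl)oxy]-3-methylbenzyl}zinc bromide | Br[Zn]Cc1cc(O[Si](C)(C)C(C)(C)C)cc(C)c1O[Si](C)(C)C(C)(C)C
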